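**Strategy.** Ring B (C5–C10) is cut at C5–C6 and C7–C8, so that its bare C6–C7 bridge between the quaternary carbons C5 and C9 becomes phenyl vinyl sulfone. C9, with its C20 methyl and the C11–C12 arm, is carried as an α-methyl-γ-butyrolactone (carbonyl carbon = C8, ring oxygen on C12) bound to C10 of a ring A enol silane (C4=C5). In one flask the C5 enolate adds to the sulfone and the C7 carbanion acylates itself on the lactone: ring B closes, C5 forms trans to 10-H, and the C12 hydroxyl is released as the handle for the side chain.

Key step: step 3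

Remark: clerodane numbering is used for all intermediates (ring A = C1–C5 and C10, ring B = C5–C10).
Remark: the enol silane is the trimethylsilyl ether and is opened with KOtBu, because an alkyllithium would also attack the lactone carbonyl.
Remark: the γ-hydroxy ketones 9, 10 and 15 can rest partly as five-membered cyclic hemiketals; the steps that follow either drain the open form or use the closed one.
Remark: the enantiomer of the oxazaborolidinium catalyst is chosen to send the nucleophile to the Si face of C3 of the enone; the first run shows the sense of induction.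

Step 1
Reactants: 1 α-methyl-γ-butyrolactone
Product: 3 3-methyl-2-(trimethylsilyloxy)-4,5-dihydrofuran, via lithium enolate 2 (not isolated)
Conditions: LiN(iPr)2 (1.1 equiv), THF, −78 °C; Me3SiCl (1.3 equiv), −78 → 0 °C; non-aqueous work-up, distillation
Reagents that add atoms: chlorotrimethylsilane, C[Si](C)(C)Cl
Why: Kinetic deprotonation and O-silylation of the fully substituted lactone enolate (silyl ketene acetal formation) should give the cyclic ketene acetal, whose double-bond geometry is fixed by the ring.

Step 2
Reactants: 3 3-methyl-2-(trimethylsilyloxy)-4,5-dihydrofuran; 4 2-methylcyclohex-2-en-1-one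
Product: 5 ring A enol silane carrying the C9 lactone
Conditions: 3 (1.5 equiv), 3,3-diphenyl-1-(2-methylphenyl)tetrahydro-1H,3H-pyrrolo[1,2-c][1,3,2]oxazaborole (C24H24BNO, 20 mol %; antipode chosen for the (9R,10S) product) activated by (CF3SO2)2NH (18 mol %), Ph3PO (25 mol %), toluene, −20 °C; Et3N, filtration through basic Al2O3
Reagents that add atoms: none
Why: In this catalytic enantioselective Mukaiyama–Michael addition the boron cation binds the enone carbonyl and leaves one face of C3 (= C10) open, the ring-locked ketene acetal should add through an open transition state (lk topicity, Si face of the enone carbon and Si face of the acetal carbon) to set C10 (S) and quaternary C9 (R) together, and silyl transfer to the enolate oxygen delivers the C4=C5 enol silane directly.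

Step 3
Reactants: 5 ring A enol silane carrying the C9 lactone; 6 phenyl vinyl sulfone
Product: 9 trans-decalin β-keto sulfone bearing the free C12 hydroxyl, via potassium enolate 7 (not isolated), via sulfonyl carbanion 8 (not isolated)
Conditions: KOtBu (1.05 equiv), THF, −78 → −20 °C; 6 (1.1 equiv, slow addition), −78 → −30 °C; LiN(iPr)2 (2.2 equiv), −78 → 0 °C; pH 7 buffer, neutral work-up
Reagents that add atoms: none
Why: KOtBu cleaves the O–Si bond to give the regiodefined potassium enolate 7 without attacking the lactone, and 7 adds in Michael fashion to phenyl vinyl sulfone to form C5–C6 and the C7 carbanion 8. The carbanion, regenerated by LiN(iPr)2 wherever internal proton transfer has parked the charge on the C3 enolate, attacks the lactone carbonyl C8 in a Dieckmann-type acyl substitution; collapse of the tetrahedral intermediate releases the C12 alkoxide, and immediate deprotonation of the β-keto sulfone makes the closure irreversible. The closest known reaction types are the Michael–Dieckmann annulation (Michael-initiated ring closure) and the acylation of α-sulfonyl carbanions by esters and lactones. Ring B closes in the 6-exo-trig mode, the C8=O bond lying outside the new ring. The new stereocentre C5 is controlled by C10: the quaternary lactone substituent blocks one face of the enolate, C6 enters anti to C9, and the ring fusion (C19 methyl against 10-H) should come out trans, while C7 is epimerisable and is erased in step 4. The step needs alkylation at C5 and not C3, which the enol silane fixes, and acylation at C8 only, which is secured because the lactone has no α-hydrogen (C9 is quaternary), the C4 ketone rests as its enolate and a C7–C4 bond would make a four-membered ring.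

Step 4
Reactants: 9 trans-decalin β-keto sulfone bearing the free C12 hydroxyl
Product: 11 C8/C12 mixed methyl ketal of the C4 ketone, via hydroxy diketone 10 (not isolated)
Conditions: SmI2 (3 equiv), THF–MeOH, −78 °C; aqueous work-up; then pyridinium p-toluenesulfonate (10 mol %), MeOH, rt
Reagents that add atoms: methanol, CO
Why: Reductive desulfonylation of the β-keto sulfone by SmI2 (electron-transfer cleavage of the C7–S bond) gives hydroxy diketone 10, whose C12 hydroxyl and C8 carbonyl should close in acidic methanol to the five-membered mixed ketal, masking both at once while the neopentylic C4 ketone stays free; the configuration at the ketal carbon is of no consequence.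

Step 5
Reactants: 11 C8/C12 mixed methyl ketal of the C4 ketone
Product: 13 C3=C4 enol triflate, via potassium enolate 12 (not isolated)
Conditions: KN(SiMe3)2 (1.3 equiv), THF, −78 °C; PhNTf2 (1.3 equiv), −78 → 0 °C
Reagents that add atoms: N-phenylbis(trifluoromethanesulfonimide), O=S(=O)(N(c1ccccc1)S(=O)(=O)C(F)(F)F)C(F)(F)F
Why: In this enol triflate formation the ketone can only enolise towards C3 because C5 is quaternary, so a single C3=C4 triflate should result, and the basic medium leaves the ketal intact.

Step 6
Reactants: 13 C3=C4 enol triflate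
Product: 15 C3=C4 methyl alkene with free C8 ketone and C12 hydroxyl, via ketal alkene 14 (not isolated)
Conditions: MeMgBr (2 equiv), Fe(acac)3 (10 mol %), THF–NMP, −20 → 0 °C; then 1 M HCl, THF, rt
Reagents that add atoms: methylmagnesium bromide, C[Mg]Br; water, O
Why: Iron-catalysed Kumada-type cross-coupling of the alkenyl triflate puts C18 on C4 with the double bond locked at C3=C4 (no dehydration regiochemistry to control), and the dilute acid then hydrolyses the mixed ketal 14 to return the C8 ketone and the C12 hydroxyl.

Step 7
Reactants: 15 C3=C4 methyl alkene with free C8 ketone and C12 hydroxyl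
Product: 16 C8(17) exocyclic methylene alcohol
Conditions: Ph3PCH3Br (4 equiv), KOtBu (4 equiv), toluene, rt → 90 °C
Reagents that add atoms: methyltriphenylphosphonium bromide, C[P+](c1ccccc1)(c1ccccc1)c1ccccc1.[Br-]
Why: Wittig methylenation with excess ylide at elevated temperature, the usual answer to hindered ketones, should turn C8=O into C8=C17; the C12 alkoxide is tolerated and any hemiketal reopens under the basic conditions.

Step 8
Reactants: 16 C8(17) exocyclic methylene alcohol
Product: 17 C12 alcohol with the complete decalin core
Conditions: H2 (4 atm), RhCl(PPh3)3 (10 mol %), benzene–EtOH (1:1), rt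
Reagents that add atoms: none
Why: Homogeneous hydrogenation with RhCl(PPh3)3 reduces the 1,1-disubstituted alkene and leaves the hindered trisubstituted C3=C4 alkene alone, and hydrogen should reach C8 from the face of 10-H, away from the axial C20 and C19 methyls, so that C17 becomes equatorial and cis to C20 (8R).

Step 9
Reactants: 17 C12 alcohol with the complete decalin core
Product: 18 C12 iodide
Conditions: PPh3 (1.3 equiv), I2 (1.3 equiv), imidazole (2.5 equiv), CH2Cl2, 0 °C → rt
Reagents that add atoms: iodine, II
Why: Appel-type iodination of the unhindered primary alcohol proceeds by SN2 displacement of the alkoxyphosphonium ion and touches no stereocentre.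

Step 10
Reactants: 19 but-2-yne-1,4-diol
Product: 20 4-(tert-butyldimethylsilyloxy)but-2-yn-1-ol
Conditions: 19 (3 equiv), TBSCl (1 equiv), imidazole (1.2 equiv), DMF, 0 °C → rt
Reagents that add atoms: tert-butyldimethylsilyl chloride, CC(C)(C)[Si](C)(C)Cl
Why: Statistical monosilylation of a symmetrical diol used in excess (silyl ether formation) should give the mono-ether, the surplus diol being removed with water.

Step 11
Reactants: 20 4-(tert-butyldimethylsilyloxy)but-2-yn-1-ol
Product: 22 (2Z)-4-(tert-butyldimethylsilyloxy)-3-iodobut-2-en-1-ol, via vinylalanate 21 (not isolated)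
Conditions: NaAlH2(OCH2CH2OMe)2 (1.6 equiv), THF, 0 °C; EtOAc; then I2 (1.5 equiv), −78 → 0 °C
Reagents that add atoms: iodine, II
Why: Hydroxyl-directed trans-hydroalumination of the propargylic alcohol places aluminium on the distal alkyne carbon in a five-membered alkoxyalanate, and iodinolysis with retention should give the Z-iodoalkene with iodine cis to CH2OH (the free hydroxyl is the future C15–OH, the silyl ether the future C16–O); low temperature suppresses β-elimination of the silyloxy group.

Step 12
Reactants: 18 C12 iodide; 22 (2Z)-4-(tert-butyldimethylsilyloxy)-3-iodobut-2-en-1-ol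
Product: 25 C15 allylic alcohol with C16 silyl ether, via alkyllithium 23 (not isolated), via borinate 24 (not isolated)
Conditions: 18, t-BuLi (2.1 equiv), Et2O, −78 °C; B-methoxy-9-BBN (1.2 equiv), THF, −78 °C → rt; then 22 (1.2 equiv), Pd(dppf)Cl2 (5 mol %), AsPh3 (10 mol %), K3PO4 (3 M aq.), DMF, rt
Reagents that add atoms: none
Why: Lithium–iodine exchange, capture of the alkyllithium by the borinic ester and B-alkyl Suzuki–Miyaura coupling of the resulting borinate with the alkenyl iodide form C12–C13 with retention of alkene geometry, so C12 ends cis to C15 and the oxygenated carbons C15 and C16 stay trans (13E).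

Step 13
Reactants: 25 C15 allylic alcohol with C16 silyl ether; 26 icosanoic acid
Product: 27 C15 icosanoate with C16 silyl ether
Conditions: 26 (1.2 equiv), DCC (1.3 equiv), DMAP (0.2 equiv), CH2Cl2, 0 °C → rt
Reagents that add atoms: none
Why: Steglich esterification acylates the only free hydroxyl, the allylic C15 alcohol, under neutral conditions.

Step 14
Reactants: 27 C15 icosanoate with C16 silyl ether
Product: 28 target, (13E)-16-hydroxycleroda-3,13-dien-15-yl icosanoate
Conditions: HF·pyridine, THF–pyridine, 0 °C → rt
Reagents that add atoms: none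
Why: Fluoride-mediated cleavage of the primary silyl ether under buffered conditions leaves the allylic ester and both alkenes untouched, and the E geometry keeps the freed C16 hydroxyl out of reach of the C15 ester, so acyl migration cannot occur.

**Compound list**

1 | α-methyl-γ-butyrolactone (3-methyloxolan-2-one, racemic) | CC1CCOC1=O | starting material
2 | lithium enolate of 1 (lithium 3-methyl-4,5-dihydrofuran-2-olate) | [Li+].CC1=C([O-])OCC1 | intermediate
3 | 3-methyl-2-(trimethylsilyloxy)-4,5-dihydrofuran | CC1=C(O[Si](C)(C)C)OCC1 | intermediate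
4 | 2-methylcyclohex-2-en-1-one | CC1=CCCCC1=O | starting material
5 | ring A enol silane carrying the C9 lactone, (3R)-3-methyl-3-[(1S)-2-methyl-3-(trimethylsilyloxy)cyclohex-2-en-1-yl]oxolan-2-one | C[Si](C)(C)OC1=C(C)[C@@H]([C@@]2(C)CCOC2=O)CCC1 | intermediate
6 | phenyl vinyl sulfone | C=CS(=O)(=O)c1ccccc1 | starting material
7 | potassium enolate of the ring A ketone (C4–O⁻, C4=C5), lactone intact | [K+].[O-]C1=C(C)[C@@H]([C@@]2(C)CCOC2=O)CCC1 | intermediate
8 | sulfonyl carbanion: Michael adduct with quaternary C5 (C19 methyl cis to C9 on ring A), carbanion at C7, lactone intact | [K+].O=S(=O)(c1ccccc1)[CH-]C[C@@]2(C)C(=O)CCC[C@@H]2[C@@]3(C)CCOC3=O | intermediate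
9 | trans-decalin β-keto sulfone (5R,9R,10S; C7 epimers): C4 ketone, C8 ketone, PhSO2 on C7, C19 methyl on C5, C20 methyl and CH2CH2OH (C11–C12) on C9; C19 and C20 cis, 10-H on the opposite face | OCC[C@@]1(C)C(=O)C(S(=O)(=O)c3ccccc3)C[C@@]2(C)C(=O)CCC[C@H]12 | intermediate
10 | hydroxy diketone: 9 without the sulfonyl group (C7 = CH2) | OCC[C@@]1(C)C(=O)CC[C@@]2(C)C(=O)CCC[C@H]12 | intermediate
11 | mixed ketal: C8 carries OCH3 and is bridged through oxygen to C12 (2-methoxyoxolane fused at C8–C9), C4 ketone free; C8 anomers | O1CC[C@@]2(C)C1(OC)CC[C@@]3(C)C(=O)CCC[C@H]23 | intermediate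
12 | potassium C3=C4 enolate of 11 | [K+].O1CC[C@@]2(C)C1(OC)CC[C@@]3(C)C([O-])=CCC[C@H]23 | intermediate
13 | C3=C4 enol triflate of 11 | O1CC[C@@]2(C)C1(OC)CC[C@@]3(C)C(OS(=O)(=O)C(F)(F)F)=CCC[C@H]23 | intermediate
14 | ketal alkene: 13 with CH3 (C18) in place of OTf | O1CC[C@@]2(C)C1(OC)CC[C@@]3(C)C(C)=CCC[C@H]23 | intermediate
15 | hydroxy ketone: C3=C4 alkene with C18 methyl, C8 ketone, C12 hydroxyl | OCC[C@@]1(C)C(=O)CC[C@@]2(C)C(C)=CCC[C@H]12 | intermediate
16 | C8(17) exocyclic methylene analogue of 15 | OCC[C@@]1(C)C(=C)CC[C@@]2(C)C(C)=CCC[C@H]12 | intermediate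
17 | 2-[(1S,2R,4aR,8aR)-1,2,4a,5-tetramethyl-1,2,3,4,4a,7,8,8a-octahydronaphthalen-1-yl]ethan-1-ol | OCC[C@@]1(C)[C@H](C)CC[C@@]2(C)C(C)=CCC[C@H]12 | intermediate
18 | (1S,2R,4aR,8aR)-1-(2-iodoethyl)-1,2,4a,5-tetramethyl-1,2,3,4,4a,7,8,8a-octahydronaphthalene | ICC[C@@]1(C)[C@H](C)CC[C@@]2(C)C(C)=CCC[C@H]12 | intermediate
19 | but-2-yne-1,4-diol | OCC#CCO | starting material
20 | 4-(tert-butyldimethylsilyloxy)but-2-yn-1-ol | OCC#CCO[Si](C)(C)C(C)(C)C | intermediate
21 | sodium cyclic alkoxy(vinyl)alanate from 20 (Al on the future C13, cis to the CH2O–Al arm) | [Na+].COCCO[Al-]1(OCCOC)OC/C=C1/CO[Si](C)(C)C(C)(C)C | intermediate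
22 | (2Z)-4-(tert-butyldimethylsilyloxy)-3-iodobut-2-en-1-ol | OC/C=C(\I)CO[Si](C)(C)C(C)(C)C | intermediate
23 | alkyllithium from 18 (Li on C12) | [Li]CC[C@@]1(C)[C@H](C)CC[C@@]2(C)C(C)=CCC[C@H]12 | intermediate
24 | lithium B-alkyl-B-methoxy-9-borabicyclo[3.3.1]nonane borinate (alkyl = C12 of the decalin unit) | [Li+].CO[B-]1(CC[C@@]3(C)[C@H](C)CC[C@@]4(C)C(C)=CCC[C@H]34)C2CCCC1CCC2 | intermediate
25 | (2E)-3-[(tert-butyldimethylsilyloxy)methyl]-5-[(1S,2R,4aR,8aR)-1,2,4a,5-tetramethyl-1,2,3,4,4a,7,8,8a-octahydronaphthalen-1-yl]pent-2-en-1-ol | OC/C=C(/CO[Si](C)(C)C(C)(C)C)CC[C@@]1(C)[C@H](C)CC[C@@]2(C)C(C)=CCC[C@H]12 | intermediate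
26 | icosanoic acid | CCCCCCCCCCCCCCCCCCCC(=O)O | starting material
27 | icosanoate of 25 (ester on C15–O, silyl ether on C16–O) | CCCCCCCCCCCCCCCCCCCC(=O)OC/C=C(/CO[Si](C)(C)C(C)(C)C)CC[C@@]1(C)[C@H](C)CC[C@@]2(C)C(C)=CCC[C@H]12 | intermediate
28 | (2E)-3-(hydroxymethyl)-5-[(1S,2R,4aR,8aR)-1,2,4a,5-tetramethyl-1,2,3,4,4a,7,8,8a-octahydronaphthalen-1-yl]pent-2-en-1-yl icosanoate, (5R,8R,9S,10R) in clerodane numbering | CCCCCCCCCCCCCCCCCCCC(=O)OC/C=C(/CO)CC[C@@]1(C)[C@H](C)CC[C@@]2(C)C(C)=CCC[C@H]12 | target

**Step count.** 14 steps in total; the longest linear sequence is 12 steps (steps 1–9 and 12–14), with steps 10–11 as a two-step side branch.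

**Steps most likely to fail**

1. Step 3. The C7 carbanion may be lost by proton transfer or may add to further vinyl sulfone (oligomerisation) faster than it closes on the neopentylic lactone carbonyl, or the hindered enolate may add too slowly. Fallback: the sulfone linchpin is replaced by an acrylate and the two bond formations are separated. It sets out from 5. The potassium enolate is made as in step 3 and added to methyl acrylate (THF, −78 → −20 °C, AcOH quench) to give keto ester lactone F1. KOtBu (2.2 equiv, THF, 0 °C → rt) then closes ring B by Dieckmann-type attack of the ester enolate on the lactone carbonyl, giving β-keto ester F2 as its stabilised enolate. Krapcho dealkoxycarbonylation (LiCl, wet DMSO, 140 °C) removes the ester, and the route is rejoined at hydroxy diketone 10, which is ketalised as in step 4.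

2. Step 2. The α-methyl enone may be too unreactive towards the chiral boron cation, so that background silyl-cation catalysis erodes enantiofacial control, and the relative topicity at C9 may be imperfect. Fallback: the enantioselective catalysis is given up for a racemic series with resolution. It sets out from 3 and 4. Catalysis by (CF3SO2)2NH alone (2 mol %, CH2Cl2, −78 °C) gives racemic enol silane F3. This is converted under the conditions of step 3 into racemic β-keto sulfone F4, from which any C9 epimer is removed on silica. The enantiomers of F4, which carry a UV-active sulfone, are separated by preparative chromatography on an amylose tris(3,5-dimethylphenylcarbamate) phase, and the (5R,9R,10S) enantiomer re-enters the route as 9.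

3. Step 7. Olefination may stall because the C8 carbonyl is neopentylic and is tied up as the cyclic hemiketal alkoxide, with enolisation competing. Fallback: the hydroxyl is blocked and a titanium carbene is used in place of the phosphorus ylide. It sets out from 15. Et3SiCl and imidazole (DMF, 0 °C) give silyl ether F5; Cp2TiMe2 (toluene, 70 °C, Petasis methylenation) gives methylene silyl ether F6; Bu4NF (THF, 0 °C) frees the alcohol and the route is rejoined at 16.

**Further compounds**

F1 | step 3 | keto ester lactone: methyl 3-[1-methyl-2-oxo-6-(3-methyl-2-oxooxolan-3-yl)cyclohexyl]propanoate, configured as 8 | COC(=O)CC[C@@]1(C)C(=O)CCC[C@@H]1[C@@]2(C)CCOC2=O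
F2 | step 3 | β-keto ester: 9 with CO2CH3 in place of the phenylsulfonyl group on C7 | OCC[C@@]1(C)C(=O)C(C(=O)OC)C[C@@]2(C)C(=O)CCC[C@H]12
F3 | step 2 | racemic enol silane (5 and its enantiomer) | C[Si](C)(C)OC1=C(C)[C@@H]([C@@]2(C)CCOC2=O)CCC1.C[Si](C)(C)OC1=C(C)[C@H]([C@]2(C)CCOC2=O)CCC1
F4 | step 2 | racemic β-keto sulfone (9 and its enantiomer) | OCC[C@@]1(C)C(=O)C(S(=O)(=O)c3ccccc3)C[C@@]2(C)C(=O)CCC[C@H]12.OCC[C@]1(C)C(=O)C(S(=O)(=O)c3ccccc3)C[C@]2(C)C(=O)CCC[C@@H]12
F5 | step 7 | triethylsilyl ether of 15 | CC[Si](CC)(CC)OCC[C@@]1(C)C(=O)CC[C@@]2(C)C(C)=CCC[C@H]12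
F6 | step 7 | triethylsilyl ether of 16 | CC[Si](CC)(CC)OCC[C@@]1(C)C(=C)CC[C@@]2(C)C(C)=CCC[C@H]12
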